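The data were generated by integration with constants of no real substance.

The closed, stirred vessel was the dawn flask, already followed for some minutes, and beside it I had the spring run with twice the substrate.

| setting | dawn | spring | flask |
|---|---|---|---|
| substrate | 10 mM | 20 mM | 10 mM |
| coupling partner | 40 mM | 40 mM | 40.0 mM |
| free catalyst | 20 µM | 20 µM | 20 µM |
| remark | the very flask that is asked about, followed so far | run made earlier |  |

| run | time / min | target / % | substrate / % |
|---|---|---|---|
| dawn | 0.333 | 1.5 | 99.3 |
| dawn | 1.00 | 6.3 | 91.9 |
| dawn | 1.50 | 11.0 | 92.0 |
| dawn | 2.50 | 14.5 | 84.8 |
| dawn | 4.00 | 25.6 | 73.3 |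
| dawn | 5.00 | 30.6 | 68.7 |
| dawn | 6.00 | 40.3 | 63.7 |
| spring | 5.00 | 16.5 | 82.4 |
| spring | 10.0 | 33.7 | 67.1 |
| spring | 15.0 | 47.4 | 52.0 |
| spring | 20.0 | 64.2 | 35.9 |
| spring | 25.0 | 80.4 | 20.9 |
| spring | 30.0 | 91.1 | 9.6 |
| spring | 40.0 | 100.8 | 0 |

(each reading ± 1 percentage point)

- apparent order in free catalyst when 30% of the substrate are converted (percent change of the rate of making target for one percent more free catalyst charged)
- apparent order in coupling partner when 30% of the substrate are converted (percent change of the rate of making target for one percent more coupling partner charged)
- factor on the rate of making target when 30% of the substrate are converted if coupling partner is charged twice over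

- what was read earlier has a scatter of 1 percentage point, one standard deviation
- no earlier run changes the charge of free catalyst; that part of a forecast is a guess
- no earlier run changes the charge of coupling partner; that part of a forecast is a guess

By 20.0 min the spring run had made 12.8 mM of target on 20 µM of free catalyst, which gives 32.1 min⁻¹. This is the turnover frequency, target made per minute per catalyst charged. The dawn flask's own reading at 5.00 min gave 30.6 min⁻¹, so the two charges of substrate gave nearly one frequency. Carried over from the spring run, the frequency put 30% conversion in the dawn flask at 4.67 min. I could reckon no order in free catalyst or coupling partner, since neither charge had been varied.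

The forecast gave 1 for the order in free catalyst, 0.03 for the order in coupling partner and 1.02 for the factor on the rate with twice the coupling partner, and it warned that “off-cycle aggregation could change that”.

The flask reached 30% at 4.70 min, at 0.622 mM min⁻¹, a frequency of 31.1 min⁻¹. Its order in free catalyst was 0.66, its order in coupling partner 0.11 and the factor 1.06.

    substrate + catalyst intermediate A → catalyst intermediate B (k = 28000 L mol⁻¹ min⁻¹)
    substrate + catalyst intermediate C ⇌ idle complex, settled at all times (K = 38.0 L mol⁻¹)
    2 catalyst intermediate D ⇌ resting dimer, settled at all times (K = 7.00 × 10⁵ L mol⁻¹)
    catalyst intermediate B ⇌ released group + catalyst intermediate C (K = 0.0120 M, k = 1100 min⁻¹)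
    catalyst intermediate D → free catalyst + target (k = 230 min⁻¹)
    coupling partner + free catalyst ⇌ catalyst intermediate A (K = 1300 L mol⁻¹, k = 5500 L mol⁻¹ min⁻¹)
    catalyst intermediate C → catalyst intermediate D (k = 4700 min⁻¹)

At 5.00 min the resting dimer, an off-cycle resting state, held 50.8% of the catalyst charged in this flask. The same flask without that binding had, at 30% conversion, 2.05 times the actual rate, and its order in free catalyst there stood at 1.0. With c(coupling partner) doubled, I applied the factor 1.06, which belongs to the rate at 30% conversion, to the carried frequency and got an estimate of 33.9 min⁻¹, which puts 30% conversion at 4.43 min, and the run with that charge took 0.949 of the time of this flask, 4.46 min.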